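Ring A, the 4-methoxy-5,6-dihydro-2-pyranone fused to the cyclobutane, is opened at O1–C2, C2–C3 and C4–OMe. Since O1 on C6 and C4 on C5 are cis on the four-membered ring, ring A is the retron of a cis-2-ethynylcyclobutanol, carbon monoxide and methanol. One flask carboxylates the alkyne C–H, adds methanol at C4 and lactonises the tertiary alcohol. The precursor 28 is the 1-styryl-2-ethynyl-3-arylcyclobutanol with TIPS-protected phenols and a C8 hydroxymethyl group already trans to the aryl group; it comes from a keteniminium–alkyne cycloaddition, hydrogenation and styrylcerium addition. The second pyranone is then grown from C8.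

Key step: step 16

Remark: atom labels O1–C8 are those of ring A (O1, C2–C6) and of the cyclobutane (C5–C8) of the target; α is the cyclobutane face carrying the C6 oxygen, β the face carrying the styryl group; ArT = 4-[tri(propan-2-yl)silyloxy]phenyl, styryl = (E)-2-ArT-ethenyl, TES = triethylsilyl, TIPS = tri(propan-2-yl)silyl.

Assumption: the (2R,5R)-amine is taken to give the (4R)-cyclobutenone 12; should the opposite sense be found, the (2S,5S)-amine is used and nothing else changes.

Step 1
Reactants: 1 4-iodophenol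
Product: 2 (4-iodophenoxy)tri(propan-2-yl)silane
Conditions: TIPSCl, imidazole, DMF, rt
Reagents that add atoms: chlorotri(propan-2-yl)silane, CC(C)[Si](Cl)(C(C)C)C(C)C
Why: Standard silyl ether formation on a phenol; the TIPS ether is chosen because it should resist the methoxide of step 16 far better than smaller silyl ethers.

Step 2
Reactants: 2 (4-iodophenoxy)tri(propan-2-yl)silane; 3 3,3-diethoxyprop-1-yne
Product: 4 [4-(3,3-diethoxyprop-1-yn-1-yl)phenoxy]tri(propan-2-yl)silane
Conditions: PdCl2(PPh3)2 (2 mol %), CuI (4 mol %), Et3N, THF, rt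
Reagents that add atoms: none
Why: Sonogashira coupling of an aryl iodide with a terminal alkyne; the acetal is inert to the amine and carries the future C4 of ring A at the aldehyde oxidation level.

Step 3
Reactants: 5 oxetan-2-one (β-propiolactone); 6 (2R,5R)-2,5-dimethylpyrrolidine
Product: 8 1-[(2R,5R)-2,5-dimethylpyrrolidin-1-yl]-3-hydroxypropan-1-one, via aluminium amide 7 (not isolated)
Conditions: 6, AlMe3, CH2Cl2, 0 °C → rt; then 5, 0 °C → rt
Reagents that add atoms: none
Why: Weinreb-type aminolysis of a lactone by the dimethylaluminium amide of the hindered amine, which attacks the strained acyl carbon (acyl–oxygen cleavage) and should give the 3-hydroxy amide.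

Step 4
Reactants: 8 1-[(2R,5R)-2,5-dimethylpyrrolidin-1-yl]-3-hydroxypropan-1-one
Product: 9 1-[(2R,5R)-2,5-dimethylpyrrolidin-1-yl]-3-(triethylsilyloxy)propan-1-one
Conditions: TESCl, imidazole, CH2Cl2, 0 °C
Reagents that add atoms: chlorotriethylsilane, CC[Si](Cl)(CC)CC
Why: Silylation of a primary alcohol; a primary TES ether is chosen because Swern conditions later convert it directly into the aldehyde (step 11).

Step 5
Reactants: 9 1-[(2R,5R)-2,5-dimethylpyrrolidin-1-yl]-3-(triethylsilyloxy)propan-1-one; 4 [4-(3,3-diethoxyprop-1-yn-1-yl)phenoxy]tri(propan-2-yl)silane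
Product: 12 (4R)-2-(diethoxymethyl)-4-[(triethylsilyloxy)methyl]-3-{4-[tri(propan-2-yl)silyloxy]phenyl}cyclobut-2-en-1-one, via keteniminium triflate 10 (not isolated), via cyclobuteniminium triflate 11 (not isolated)
Conditions: 9, Tf2O, 2,4,6-collidine, CH2Cl2, −20 °C → rt; 4, rt → 40 °C; then H2O, aq. NaHCO3, rt
Reagents that add atoms: water, O
Why: Keteniminium–alkyne [2+2] cycloaddition and iminium hydrolysis, in which the aryl alkyne attacks the keteniminium carbon through its acetal-bearing carbon (aryl-stabilised vinyl cation), so the aryl group ends at C7, and ring closure at the enamine carbon on the face left open by the C2-symmetric pyrrolidine should set C8, which cannot racemise because enolisation would give a cyclobutadiene.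

Step 6
Reactants: 12 (4R)-cyclobutenone
Product: 13 all-cis cyclobutanone [C5: CH(OEt)2; C7: ArT; C8: CH2OTES; all three on one face]
Conditions: H2 (3 bar), 10% Pd/C, EtOAc, rt
Reagents that add atoms: none
Why: Heterogeneous syn-hydrogenation of the strained enone double bond from the face opposite the C8 substituent should set C5 and C7 and give the all-cis ketone; ethyl acetate keeps the TES ether and the acetal intact.

Step 7
Reactants: 14 4-hydroxybenzaldehyde
Product: 15 4-[tri(propan-2-yl)silyloxy]benzaldehyde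
Conditions: TIPSCl, imidazole, DMF, rt
Reagents that add atoms: chlorotri(propan-2-yl)silane, CC(C)[Si](Cl)(C(C)C)C(C)C
Why: Standard silyl ether formation on a phenol, matching the protecting group of the other ring.

Step 8
Reactants: 15 4-[tri(propan-2-yl)silyloxy]benzaldehyde
Product: 16 {4-[(E)-2-iodoethenyl]phenoxy}tri(propan-2-yl)silane
Conditions: CrCl2, CHI3, THF, 0 °C → rt
Reagents that add atoms: iodoform, IC(I)I
Why: Takai olefination, which is E-selective for aromatic aldehydes and tolerates the aryl silyl ether.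

Step 9
Reactants: 16 {4-[(E)-2-iodoethenyl]phenoxy}tri(propan-2-yl)silane; 13 all-cis cyclobutanone
Product: 19 cyclobutanol [C6: OH(α) + styryl(β); C5: CH(OEt)2(α); C7: ArT(α); C8: CH2OTES(α)], via styryllithium 17 (not isolated), via styrylcerium dichloride 18 (not isolated)
Conditions: 16, t-BuLi, Et2O, −78 °C; CeCl3, THF, −78 °C; then 13, −78 °C
Reagents that add atoms: none
Why: Iodine–lithium exchange with retention of alkene geometry, transmetalation to the weakly basic organocerium and 1,2-addition to the enolisable ketone; attack on the face opposite the three cis substituents should set C6 with the hydroxyl cis to them.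

Step 10
Reactants: 19 cyclobutanol
Product: 20 silyl ether [C6: OTES(α) + styryl(β); C5: CH(OEt)2(α); C7: ArT(α); C8: CH2OTES(α)]
Conditions: TESOTf, 2,6-lutidine, CH2Cl2, −78 °C
Reagents that add atoms: triethylsilyl trifluoromethanesulfonate, CC[Si](CC)(CC)OS(=O)(=O)C(F)(F)F
Why: Silyl triflate silylation of a hindered tertiary alcohol at a temperature at which the acetal is not activated; the silyl ether blocks retro-aldol opening of the cyclobutane once aldehydes stand next to C6.

Step 11
Reactants: 20 silyl ether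
Product: 22 trans aldehyde [C6: OTES(α) + styryl(β); C5: CH(OEt)2(α); C7: ArT(α); C8: CHO(β)], via cis aldehyde 21 (not isolated)
Conditions: (COCl)2, DMSO, CH2Cl2, −78 → −40 °C; Et3N, −78 °C → rt; then DBU (0.2 equiv), rt
Reagents that add atoms: none
Why: Swern oxidation applied directly to the primary TES ether (oxidative desilylation, selective over tertiary and aryl silyl ethers), then base-mediated epimerisation of the only enolisable centre, which should move the C8 formyl group away from the cis aryl, silyloxy and acetal groups to the thermodynamically preferred β face it has in the target.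

Step 12
Reactants: 22 trans aldehyde
Product: 23 alcohol [C6: OTES(α) + styryl(β); C5: CH(OEt)2(α); C7: ArT(α); C8: CH2OH(β)]
Conditions: NaBH4, EtOH/THF, 0 °C
Reagents that add atoms: none
Why: Hydride reduction of the aldehyde stores C8 in its final configuration as a non-enolisable primary alcohol.

Step 13
Reactants: 23 alcohol
Product: 26 aldehyde [C6: OTES(α) + styryl(β); C5: CHO(α); C7: ArT(α); C8: CH2OTES(β)], via silylated acetal 24 (not isolated), via collidinium salt 25 (not isolated)
Conditions: TESOTf, 2,4,6-collidine, CH2Cl2, 0 °C; then H2O, rt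
Reagents that add atoms: triethylsilyl trifluoromethanesulfonate, CC[Si](CC)(CC)OS(=O)(=O)C(F)(F)F; water, O
Why: Silyl triflate–collidine acetal cleavage, in which the acetal is ionised, the oxocarbenium ion is held as a pyridinium salt and water releases the aldehyde under nearly neutral conditions, while the primary alcohol is silylated in the same flask; the C8 oxygen is now trans and cannot trap the oxocarbenium ion, and C5 is untouched.

Step 14
Reactants: 26 aldehyde
Product: 27 alkyne [C6: OTES(α) + styryl(β); C5: C≡CH(α); C7: ArT(α); C8: CH2OTES(β)]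
Conditions: TMSCHN2, n-BuLi, THF, −78 °C; then 26, −78 → 0 °C
Reagents that add atoms: (trimethylsilyl)diazomethane, C[Si](C)(C)C=[N+]=[N-]
Why: Colvin homologation (addition of lithiated trimethylsilyldiazomethane, Peterson-type loss of silanolate, 1,2-hydride shift of the alkylidene carbene), run at −78 °C without the basic methanol that would epimerise C5.

Step 15
Reactants: 27 alkyne
Product: 28 precursor diol [C6: OH(α) + styryl(β); C5: C≡CH(α); C7: ArT(α); C8: CH2OH(β)]
Conditions: HF·pyridine, pyridine, THF, 0 °C → rt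
Reagents that add atoms: none
Why: Buffered acidic fluoride desilylation removes the two alkyl TES ethers, while the aryl TIPS ethers, which are labile mainly to basic fluoride, should remain.

Step 16
Reactants: 28 precursor diol; 29 carbon monoxide; 30 methanol
Product: 33 ring A bicycle: 8-(hydroxymethyl)-5-methoxy-1-styryl-7-ArT-2-oxabicyclo[4.2.0]oct-4-en-3-one (configuration as in 41), via ynoate 31 (not isolated), via methoxy enoate 32 (not isolated)
Conditions: PdCl2 (5 mol %), CuCl2 (2.2 equiv), NaOAc (2.2 equiv), CO (1 atm), MeOH, rt; Ar purge; then NaOMe (6 equiv), 0 °C → rt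
Reagents that add atoms: none
Why: Divalent palladium, CO and methanol form a methoxycarbonylpalladium species that takes up the acetylide generated with NaOAc; reductive elimination gives ynoate 31 (C2–C3) and zerovalent palladium, which CuCl2 reoxidises, the closest known reaction being the oxidative methoxycarbonylation of terminal alkynes. Methoxide then adds to the ynoate β-carbon C4, the enoate isomers equilibrate through the β,β-dimethoxy ester, and only the E isomer 32, whose ester is cis to C5, is drained by attack of the C6 alkoxide on the ester carbonyl, as in the methoxide-mediated conversion of δ-hydroxy ynoates into kavalactone-type 4-methoxy-5,6-dihydro-2-pyranones. Ring A is closed by this 6-exo-trig acyl substitution (O1–C2). No stereocentre is created; the cis ring fusion follows from the cis hydroxyl/ethynyl relation fixed in steps 6 and 9. The step needs chemoselectivity for alkyne C–H carbonylation over alkoxycarbonylation through the substrate hydroxyls and over palladium-induced ring expansion of the alkenylcyclobutanol, which the acetate base, the CO atmosphere, methanol as solvent and the shielded tertiary hydroxyl should secure, and regioselective β-addition, which is intrinsic to the ynoate. The trans C8 hydroxymethyl group can reach neither C2 nor C4, and the TIPS ethers are chosen to survive the brief methoxide exposure.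

Step 17
Reactants: 33 ring A bicycle
Product: 34 aldehyde: 5-methoxy-3-oxo-1-styryl-7-ArT-2-oxabicyclo[4.2.0]oct-4-ene-8-carbaldehyde (configuration as in 41)
Conditions: DMP, pyridine, CH2Cl2, 0 °C → rt
Reagents that add atoms: none
Why: Dess–Martin oxidation of the primary alcohol without base; C8 is already in its final, thermodynamically preferred configuration, so no epimerisation of this β-acyloxy aldehyde, which would invite E1cB loss of O1, is needed.

Step 18
Reactants: 34 aldehyde; 35 2,2,6-trimethyl-4H-1,3-dioxin-4-one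
Product: 37 aldol adduct: 8-[2-(2,2-dimethyl-4-oxo-4H-1,3-dioxin-6-yl)-1-hydroxyethyl] bicycle (carbinol epimers; other centres as in 41), via lithium dienolate 36 (not isolated)
Conditions: 35, LiN(iPr)2, THF, −78 °C; then 34, −78 °C; AcOH, −78 °C
Reagents that add atoms: none
Why: Vinylogous aldol addition of the dioxinone dienolate through its γ-carbon to the aldehyde, which at −78 °C should be much faster than attack on the hindered vinylogous carbonate of ring A; the new carbinol centre is formed without control and is removed in step 19.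

Step 19
Reactants: 37 aldol adduct
Product: 38 keto dioxinone: 8-[(2,2-dimethyl-4-oxo-4H-1,3-dioxin-6-yl)acetyl] bicycle (configuration as in 41)
Conditions: DMP, pyridine, CH2Cl2, rt
Reagents that add atoms: none
Why: Dess–Martin oxidation of the secondary alcohol to the β-keto dioxinone, which also removes the uncontrolled carbinol centre.

Step 20
Reactants: 38 keto dioxinone
Product: 40 bis-TIPS ether of the target, via hydroxypyranone 39 (not isolated)
Conditions: PhMe, 110 °C; then Me2SO4, K2CO3, acetone, rt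
Reagents that add atoms: dimethyl sulfate, COS(=O)(=O)OC
Why: Thermal retro-[4+2] loss of acetone gives an acylketene that the enol oxygen of the neighbouring ketone captures to form the 4-hydroxy-2-pyranone, and O-methylation of its acidic 4-hydroxyl with dimethyl sulfate should give the 4-methoxy-2-pyranone.

Step 21
Reactants: 40 bis-TIPS ether of the target
Product: 41 (1R,6S,7S,8S)-7-(4-hydroxyphenyl)-1-[(E)-2-(4-hydroxyphenyl)ethenyl]-5-methoxy-8-(4-methoxy-2-oxo-2H-pyran-6-yl)-2-oxabicyclo[4.2.0]oct-4-en-3-one (CNP0228336.2)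
Conditions: TBAF, AcOH (1:1), THF, 0 °C → rt
Reagents that add atoms: none
Why: Fluoride-mediated cleavage of the two aryl silyl ethers, buffered with acetic acid so that no free phenoxide can expel the allylic lactone oxygen at C6 or open the cyclobutane.

Compound list

1 | 4-iodophenol | Oc1ccc(I)cc1 | starting material
2 | (4-iodophenoxy)tri(propan-2-yl)silane | CC(C)[Si](Oc1ccc(I)cc1)(C(C)C)C(C)C | intermediate
3 | 3,3-diethoxyprop-1-yne | C#CC(OCC)OCC | starting material
4 | [4-(3,3-diethoxyprop-1-yn-1-yl)phenoxy]tri(propan-2-yl)silane | CCOC(OCC)C#Cc1ccc(O[Si](C(C)C)(C(C)C)C(C)C)cc1 | intermediate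
5 | oxetan-2-one (β-propiolactone) | O=C1CCO1 | starting material
6 | (2R,5R)-2,5-dimethylpyrrolidine | C[C@@H]1CC[C@@H](C)N1 | starting material
7 | aluminium amide: [(2R,5R)-2,5-dimethylpyrrolidin-1-yl]dimethylaluminium | C[C@@H]1CC[C@@H](C)N1[Al](C)C | intermediate
8 | 1-[(2R,5R)-2,5-dimethylpyrrolidin-1-yl]-3-hydroxypropan-1-one | C[C@@H]1CC[C@@H](C)N1C(=O)CCO | intermediate
9 | 1-[(2R,5R)-2,5-dimethylpyrrolidin-1-yl]-3-(triethylsilyloxy)propan-1-one | C[C@@H]1CC[C@@H](C)N1C(=O)CCO[Si](CC)(CC)CC | intermediate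
10 | keteniminium triflate: (2R,5R)-2,5-dimethyl-1-[3-(triethylsilyloxy)prop-1-en-1-ylidene]pyrrolidin-1-ium trifluoromethanesulfonate | C[C@@H]1CC[C@@H](C)[N+]1=C=CCO[Si](CC)(CC)CC.[O-]S(=O)(=O)C(F)(F)F | intermediate
11 | cyclobuteniminium triflate: iminium salt of ketone 12 with amine 6 (C8 as in 12) | C[C@@H]1CC[C@@H](C)[N+]1=C3C(C(OCC)OCC)=C(c2ccc(O[Si](C(C)C)(C(C)C)C(C)C)cc2)[C@@H]3CO[Si](CC)(CC)CC.[O-]S(=O)(=O)C(F)(F)F | intermediate
12 | (4R)-2-(diethoxymethyl)-4-[(triethylsilyloxy)methyl]-3-{4-[tri(propan-2-yl)silyloxy]phenyl}cyclobut-2-en-1-one | O=C1C(C(OCC)OCC)=C(c2ccc(O[Si](C(C)C)(C(C)C)C(C)C)cc2)[C@@H]1CO[Si](CC)(CC)CC | intermediate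
13 | all-cis cyclobutanone [C5: CH(OEt)2; C7: ArT; C8: CH2OTES; all three on one face] | O=C1[C@H](C(OCC)OCC)[C@H](c2ccc(O[Si](C(C)C)(C(C)C)C(C)C)cc2)[C@@H]1CO[Si](CC)(CC)CC | intermediate
14 | 4-hydroxybenzaldehyde | O=Cc1ccc(O)cc1 | starting material
15 | 4-[tri(propan-2-yl)silyloxy]benzaldehyde | O=Cc1ccc(O[Si](C(C)C)(C(C)C)C(C)C)cc1 | intermediate
16 | {4-[(E)-2-iodoethenyl]phenoxy}tri(propan-2-yl)silane | I/C=C/c1ccc(O[Si](C(C)C)(C(C)C)C(C)C)cc1 | intermediate
17 | styryllithium: [(E)-2-ArT-ethenyl]lithium | [Li]/C=C/c1ccc(O[Si](C(C)C)(C(C)C)C(C)C)cc1 | intermediate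
18 | styrylcerium dichloride: dichloro[(E)-2-ArT-ethenyl]cerium | Cl[Ce](Cl)/C=C/c1ccc(O[Si](C(C)C)(C(C)C)C(C)C)cc1 | intermediate
19 | cyclobutanol [C6: OH(α) + styryl(β); C5: CH(OEt)2(α); C7: ArT(α); C8: CH2OTES(α)] | O[C@]1(/C=C/c2ccc(O[Si](C(C)C)(C(C)C)C(C)C)cc2)[C@H](C(OCC)OCC)[C@H](c2ccc(O[Si](C(C)C)(C(C)C)C(C)C)cc2)[C@@H]1CO[Si](CC)(CC)CC | intermediate
20 | silyl ether [C6: OTES(α) + styryl(β); C5: CH(OEt)2(α); C7: ArT(α); C8: CH2OTES(α)] | CC[Si](CC)(CC)O[C@]1(/C=C/c2ccc(O[Si](C(C)C)(C(C)C)C(C)C)cc2)[C@H](C(OCC)OCC)[C@H](c2ccc(O[Si](C(C)C)(C(C)C)C(C)C)cc2)[C@@H]1CO[Si](CC)(CC)CC | intermediate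
21 | cis aldehyde [as 20, but C8: CHO(α)] | CC[Si](CC)(CC)O[C@]1(/C=C/c2ccc(O[Si](C(C)C)(C(C)C)C(C)C)cc2)[C@H](C(OCC)OCC)[C@H](c2ccc(O[Si](C(C)C)(C(C)C)C(C)C)cc2)[C@@H]1C=O | intermediate
22 | trans aldehyde [C6: OTES(α) + styryl(β); C5: CH(OEt)2(α); C7: ArT(α); C8: CHO(β)] | CC[Si](CC)(CC)O[C@]1(/C=C/c2ccc(O[Si](C(C)C)(C(C)C)C(C)C)cc2)[C@H](C(OCC)OCC)[C@H](c2ccc(O[Si](C(C)C)(C(C)C)C(C)C)cc2)[C@H]1C=O | intermediate
23 | alcohol [as 22, but C8: CH2OH(β)] | CC[Si](CC)(CC)O[C@]1(/C=C/c2ccc(O[Si](C(C)C)(C(C)C)C(C)C)cc2)[C@H](C(OCC)OCC)[C@H](c2ccc(O[Si](C(C)C)(C(C)C)C(C)C)cc2)[C@H]1CO | intermediate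
24 | silylated acetal [as 23, but C8: CH2OTES(β)] | CC[Si](CC)(CC)O[C@]1(/C=C/c2ccc(O[Si](C(C)C)(C(C)C)C(C)C)cc2)[C@H](C(OCC)OCC)[C@H](c2ccc(O[Si](C(C)C)(C(C)C)C(C)C)cc2)[C@H]1CO[Si](CC)(CC)CC | intermediate
25 | collidinium salt [as 24, but C5: CH(OEt)(2,4,6-trimethylpyridinium-1-yl)(α), triflate; N,O-acetal carbon unassigned] | CC[Si](CC)(CC)O[C@]1(/C=C/c2ccc(O[Si](C(C)C)(C(C)C)C(C)C)cc2)[C@H](C(OCC)[n+]2c(C)cc(C)cc2C)[C@H](c2ccc(O[Si](C(C)C)(C(C)C)C(C)C)cc2)[C@H]1CO[Si](CC)(CC)CC.[O-]S(=O)(=O)C(F)(F)F | intermediate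
26 | aldehyde [C6: OTES(α) + styryl(β); C5: CHO(α); C7: ArT(α); C8: CH2OTES(β)] | CC[Si](CC)(CC)O[C@]1(/C=C/c2ccc(O[Si](C(C)C)(C(C)C)C(C)C)cc2)[C@H](C=O)[C@H](c2ccc(O[Si](C(C)C)(C(C)C)C(C)C)cc2)[C@H]1CO[Si](CC)(CC)CC | intermediate
27 | alkyne [as 26, but C5: C≡CH(α)] | CC[Si](CC)(CC)O[C@]1(/C=C/c2ccc(O[Si](C(C)C)(C(C)C)C(C)C)cc2)[C@H](C#C)[C@H](c2ccc(O[Si](C(C)C)(C(C)C)C(C)C)cc2)[C@H]1CO[Si](CC)(CC)CC | intermediate
28 | precursor diol [C6: OH(α) + styryl(β); C5: C≡CH(α); C7: ArT(α); C8: CH2OH(β)] | O[C@]1(/C=C/c2ccc(O[Si](C(C)C)(C(C)C)C(C)C)cc2)[C@H](C#C)[C@H](c2ccc(O[Si](C(C)C)(C(C)C)C(C)C)cc2)[C@H]1CO | intermediate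
29 | carbon monoxide | [C-]#[O+] | starting material
30 | methanol | CO | starting material
31 | ynoate [as 28, but C5: C≡C–CO2Me(α)] | O[C@]1(/C=C/c2ccc(O[Si](C(C)C)(C(C)C)C(C)C)cc2)[C@H](C#CC(=O)OC)[C@H](c2ccc(O[Si](C(C)C)(C(C)C)C(C)C)cc2)[C@H]1CO | intermediate
32 | methoxy enoate [as 28, but C5: (E)-C(OMe)=CH–CO2Me(α), ester cis to C5] | O[C@]1(/C=C/c2ccc(O[Si](C(C)C)(C(C)C)C(C)C)cc2)[C@H](/C(OC)=C\C(=O)OC)[C@H](c2ccc(O[Si](C(C)C)(C(C)C)C(C)C)cc2)[C@H]1CO | intermediate
33 | ring A bicycle: 8-(hydroxymethyl)-5-methoxy-1-styryl-7-ArT-2-oxabicyclo[4.2.0]oct-4-en-3-one (configuration as in 41) | COC1=CC(=O)O[C@]2(/C=C/c3ccc(O[Si](C(C)C)(C(C)C)C(C)C)cc3)[C@H]1[C@H](c1ccc(O[Si](C(C)C)(C(C)C)C(C)C)cc1)[C@H]2CO | intermediate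
34 | aldehyde: 5-methoxy-3-oxo-1-styryl-7-ArT-2-oxabicyclo[4.2.0]oct-4-ene-8-carbaldehyde (configuration as in 41) | COC1=CC(=O)O[C@]2(/C=C/c3ccc(O[Si](C(C)C)(C(C)C)C(C)C)cc3)[C@H]1[C@H](c1ccc(O[Si](C(C)C)(C(C)C)C(C)C)cc1)[C@H]2C=O | intermediate
35 | 2,2,6-trimethyl-4H-1,3-dioxin-4-one | CC1=CC(=O)OC(C)(C)O1 | starting material
36 | lithium dienolate: lithium 2,2-dimethyl-6-methylidene-6H-1,3-dioxin-4-olate | C=C1C=C(O[Li])OC(C)(C)O1 | intermediate
37 | aldol adduct: 8-[2-(2,2-dimethyl-4-oxo-4H-1,3-dioxin-6-yl)-1-hydroxyethyl] bicycle (carbinol epimers; other centres as in 41) | COC1=CC(=O)O[C@]2(/C=C/c3ccc(O[Si](C(C)C)(C(C)C)C(C)C)cc3)[C@H]1[C@H](c1ccc(O[Si](C(C)C)(C(C)C)C(C)C)cc1)[C@H]2C(O)CC1=CC(=O)OC(C)(C)O1 | intermediate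
38 | keto dioxinone: 8-[(2,2-dimethyl-4-oxo-4H-1,3-dioxin-6-yl)acetyl] bicycle (configuration as in 41) | COC1=CC(=O)O[C@]2(/C=C/c3ccc(O[Si](C(C)C)(C(C)C)C(C)C)cc3)[C@H]1[C@H](c1ccc(O[Si](C(C)C)(C(C)C)C(C)C)cc1)[C@H]2C(=O)CC1=CC(=O)OC(C)(C)O1 | intermediate
39 | hydroxypyranone: 8-(4-hydroxy-2-oxo-2H-pyran-6-yl) bicycle (configuration as in 41) | COC1=CC(=O)O[C@]2(/C=C/c3ccc(O[Si](C(C)C)(C(C)C)C(C)C)cc3)[C@H]1[C@H](c1ccc(O[Si](C(C)C)(C(C)C)C(C)C)cc1)[C@H]2c1cc(O)cc(=O)o1 | intermediate
40 | bis-TIPS ether of the target | COC1=CC(=O)O[C@]2(/C=C/c3ccc(O[Si](C(C)C)(C(C)C)C(C)C)cc3)[C@H]1[C@H](c1ccc(O[Si](C(C)C)(C(C)C)C(C)C)cc1)[C@H]2c1cc(OC)cc(=O)o1 | intermediate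
41 | (1R,6S,7S,8S)-7-(4-hydroxyphenyl)-1-[(E)-2-(4-hydroxyphenyl)ethenyl]-5-methoxy-8-(4-methoxy-2-oxo-2H-pyran-6-yl)-2-oxabicyclo[4.2.0]oct-4-en-3-one (CNP0228336.2) | COC1=CC(=O)O[C@]2(/C=C/c3ccc(O)cc3)[C@H]1[C@H](c1ccc(O)cc1)[C@H]2c1cc(OC)cc(=O)o1 | target

Total step count: 21. Longest linear sequence: 17 steps (steps 1, 2, 5, 6 and 9–21).

Steps most likely to fail

1. Step 16. The free tertiary hydroxyl next to palladium may divert the reaction. Divalent palladium could trigger ring expansion of the alkenylcyclobutanol, or an alkoxycarbonylative cyclisation through the hydroxyl could replace C–H carbonylation. In the methoxide stage the aryl silyl groups may be lost or the strained alkoxide may fragment. The fallback sets out from 27 and uses no palladium. Deprotonation of the alkyne with n-BuLi (THF, −78 °C) and quenching with methyl chloroformate should give the bis(silyl ether) ynoate F1. HF·pyridine/pyridine in THF then removes both TES groups to give hydroxy ynoate 31. Brief treatment with NaOMe in MeOH at 0 °C adds methanol and lactonises by way of 32, and the route is rejoined at 33.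

2. Step 5. Facial discrimination in the ring-closing C–C bond formation may be insufficient, so that 12 is formed with low enantiomeric purity. The fallback sets out from 4 and takes the absolute configuration from a separation instead of from induction. N,N-Dimethyl-3-(triethylsilyloxy)propanamide F2 (commercial 3-hydroxy-N,N-dimethylpropanamide, TESCl, imidazole) is activated with Tf2O/2,4,6-collidine to the achiral keteniminium triflate F3. Its addition to 4 gives the racemic cyclobuteniminium triflate F4, and hydrolysis gives the racemic cyclobutenone, that is 12 together with its enantiomer F5. The two are separated by preparative chromatography on a chiral stationary phase (cellulose tris(3,5-dimethylphenylcarbamate), supercritical CO2/propan-2-ol). The route is rejoined at 12.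

3. Step 14. The crowded aldehyde 26 may be enolised by the lithiated diazomethane before it is attacked. This would invert C5 to the more stable trans arrangement and destroy the cis relation that step 16 needs. The fallback sets out from 26 and uses the Corey–Fuchs sequence. The non-basic dibromomethylene ylide (CBr4, PPh3, Zn, CH2Cl2, 0 °C) should convert 26 into the dibromoalkene F6. n-BuLi (2.2 equiv, THF, −78 °C, then water) then gives the terminal alkyne by bromine–lithium exchange and Fritsch–Buttenberg–Wiechell rearrangement. The route is rejoined at 27.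

Further compounds

F1 | step 16 | bis(silyl ether) ynoate [C6: OTES(α) + styryl(β); C5: C≡C–CO2Me(α); C7: ArT(α); C8: CH2OTES(β)] | CC[Si](CC)(CC)O[C@]1(/C=C/c2ccc(O[Si](C(C)C)(C(C)C)C(C)C)cc2)[C@H](C#CC(=O)OC)[C@H](c2ccc(O[Si](C(C)C)(C(C)C)C(C)C)cc2)[C@H]1CO[Si](CC)(CC)CC
F2 | step 5 | N,N-dimethyl-3-(triethylsilyloxy)propanamide | CN(C)C(=O)CCO[Si](CC)(CC)CC
F3 | step 5 | N,N-dimethyl-N-[3-(triethylsilyloxy)prop-1-en-1-ylidene]ammonium trifluoromethanesulfonate | C[N+](C)=C=CCO[Si](CC)(CC)CC.[O-]S(=O)(=O)C(F)(F)F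
F4 | step 5 | racemic N,N-dimethyl cyclobuteniminium triflate of 12 (C8 not defined) | C[N+](C)=C1C(C(OCC)OCC)=C(c2ccc(O[Si](C(C)C)(C(C)C)C(C)C)cc2)C1CO[Si](CC)(CC)CC.[O-]S(=O)(=O)C(F)(F)F
F5 | step 5 | (4S)-2-(diethoxymethyl)-4-[(triethylsilyloxy)methyl]-3-{4-[tri(propan-2-yl)silyloxy]phenyl}cyclobut-2-en-1-one (enantiomer of 12) | O=C1C(C(OCC)OCC)=C(c2ccc(O[Si](C(C)C)(C(C)C)C(C)C)cc2)[C@H]1CO[Si](CC)(CC)CC
F6 | step 14 | dibromoalkene [C6: OTES(α) + styryl(β); C5: CH=CBr2(α); C7: ArT(α); C8: CH2OTES(β)] | CC[Si](CC)(CC)O[C@]1(/C=C/c2ccc(O[Si](C(C)C)(C(C)C)C(C)C)cc2)[C@H](C=C(Br)Br)[C@H](c2ccc(O[Si](C(C)C)(C(C)C)C(C)C)cc2)[C@H]1CO[Si](CC)(CC)CC
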